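The constants are assumed; what happens was integrated by code.

Set minutes against hours first: in this flask the exchange between substrate and dormant form relaxes with a half-life of 0.946 min, far shorter than the 6.0 h of the step to side product.

- how much target there is at 10 h, in percent of the substrate charged
- concentration of dissolved gas in solution at 10 h, in percent of saturation

substrate 0.050 M; gas phase 9.7 mM (held); time 10 h

    gas phase ⇌ dissolved gas, rate k1*(csat - [dissolved gas]) (k1 = 0.00866 s⁻¹, csat = 9.7 mM)
    substrate + dissolved gas → target (k2 = 0.151 L mol⁻¹ s⁻¹)
    substrate → side product (k3 = 3.19 × 10⁻⁵ s⁻¹)
    substrate ⇌ dormant form (K4 = 6.6, k4 = 0.0106 s⁻¹)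
    2 dissolved gas → self-condensation product (k5 = 0.138 L mol⁻¹ s⁻¹)

- a step written with two of one species runs at k times the square of its concentration and takes two of it each time
- at the start none of the gas is dissolved
- run time (flask): 10 h

Replace the rising curve of dissolved gas by one level, where transfer into solution balances the loss to self-condensation: 7.77 mM. At that level free substrate is used pseudo-first-order at 0.0723 min⁻¹, of which 97.4% makes target. Now take the pool, substrate plus dormant form. Its free part is one in 7.60, which stretches the free time, and a dormant molecule also waits 0.173 h to return. The sum is the pool lifetime, the time in which the pool falls by a factor e: 1.92 h.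

| Half-life of | Value |
|---|---|
| dissolved gas, back to its level | 0.892 min |
| substrate and dormant form, relaxing | 0.946 min |
| free substrate | 9.58 min |
| pool | 1.33 h |

Read down. The first row is far shorter than the last, so one level may stand in for the curve. The third row is 10.1 times the second, so the exchange keeps ahead of the use of free substrate, and the waiting term is 8.99% of the lifetime. The error of the level: once the exchange has relaxed, free substrate pulls dissolved gas down to about 7.21 mM, a dip of 7.21% that I let fade with the pool, so over the 5.20 lifetimes run it averages about 1.39%. I commit to 0.553% of the pool left, 96.8% target and 80.1% of saturation.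

The forecast says 96.8% (95% to 98%) and 80% (78% to 82%), with the dormant form “quickly equilibrated”.

The simulation gives 96.6% target and dissolved gas at 80.1% of saturation. At 1.00 h dissolved gas stood lower, at 76.9% of saturation. Use the pool lifetime on this flask at 10.0 h: it leaves 0.553%, and substrate plus dormant form come to 0.542%. Now read the same flask at 4.0 h: the lifetime leaves 12.5% of the pool and gives 85.3% target, and that flask holds 12.6% and 84.9%.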